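## The problem

Compound 15 is a 7,9'-epoxylignan: a tetrahydrofuran (ring atoms O1, C2, C3, C4, C5) with a 4-hydroxy-3-methoxyphenyl group on C2, a hydroxymethyl group (C9) on C3 and a secondary benzylic carbinol (C7', again 4-hydroxy-3-methoxyphenyl) on C4; C5 is an unsubstituted methylene. The skeleton is two C6–C3 units joined through C3–C4, so a synthesis must make that bond, the ring ether and one aryl–carbon connection with little waste. Four stereocentres must be fixed: C2 (R), C3 (S) and C4 (S) on the ring and C7' (S) beside it. The ring substituents are 2,3-trans and 3,4-cis, which places the C2 aryl group and the C4 side chain trans. C4 is the natural control element. It is the only centre adjacent to C7', and because C9 and the C7' oxygen stand in a 1,4-relation they can be tied into a γ-lactone whose cis ring fusion dictates C3. C2 has no such relay to C4 and must be set together with C4 or by a catalyst. Both benzylic C–O bonds (C2–O1 and C7'–OH) are para to an oxygen substituent: they ionise under acid, are expelled through quinone methides once the phenols are free and basic, and are open to hydrogenolysis; the free phenols are easily oxidised. The enabling feature is the pair of paths leaving C3. O1–C2(aryl)–C3 is the pattern of an alkoxide added to an arylidene malonate if C3 temporarily carries two ester groups (one the future C9). C3–C4(C7')–C5–O1 is the pattern of a malonate added to the substituted end of an allyl unit if C7' is the inner carbon of a vinyl group. The ring is therefore the formal [3+2] adduct of an oxygen-terminated allyl dipole and a Michael acceptor.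

## Retrosynthesis

**15 ⇒ 14 (phenol unmasking).** The two phenolic O–H bonds are traced back to O–benzyl bonds. Benzyl ethers tolerate every later condition (amine catalysis, zerovalent palladium, periodate, a Grignard reagent, hot chloride, hydride) and leave under neutral conditions. Acetal groups would need acid, which threatens both benzylic C–O bonds; aryl silyl ethers would not survive hot chloride. Dibenzyl ether 14 is no simpler in skeleton, but it keeps the quinone-methide liability out of all earlier stages. The forward step must stop at the aryl benzyl ethers.

**14 ⇒ 13 (lactone as a tied 1,4-diol).** The C9 hydroxyl and the C7' hydroxyl are joined retrosynthetically into one γ-lactone (C9 as carbonyl, O on C7'). Against separate reduction of a C9 ester and a C7' ketone, one hydride step then makes both hydroxyls, and C7' is already configured. In 13 the 3,4-cis relation is a consequence of ring fusion, not of selectivity. The forward reduction must not disturb the α-centre C3.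

**13 ⇒ 12 (extra ester on C3).** A methoxycarbonyl group is added to C3. This makes C3 a malonate carbon, which both bond formations of the key step require. Because the group is removed only after the lactone exists, C3 is never set by an external reagent. The forward step is a dealkoxycarbonylation that must spare the benzylic lactone C–O bond.

**12 ⇒ 7 + 9 (C7'–aryl bond and lactone C–O bond).** Cutting the aryl–C7' bond and the lactone acyl–oxygen bond gives aldehyde 7 and aryl bromide 9, used as its Grignard reagent 10; the adduct 11 closes to 12. This is preferred to carrying the second aryl group through the cycloaddition on the allyl unit, which would leave C7' as an alkene carbon in need of regio- and stereoselective hydration. The union is convergent, C4 can direct the new centre by the Felkin–Anh model, and only the ester cis to C7' can lactonise. The precursors lack two stereocentres, one ring and one aryl group. The forward step needs facial selectivity and aldehyde-over-ester chemoselectivity.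

**7 ⇒ 5 (aldehyde from vinyl).** The formyl group is traced to a vinyl group, cutting C7'=O back to C7'=CH2. A vinyl group is exactly what π-allyl chemistry leaves on C4, and it can be cleaved under buffered conditions. The forward step must not epimerise C4.

**5 ⇒ 3 + 4 (the ring; O1–C2 and C3–C4).** Cutting O1–C2 and C3–C4 divides the ring into a three-atom piece (O1, C5, C4 with its vinyl group) and a two-atom piece (C2, C3). These are racemic vinylethylene carbonate 4 and arylidene malonate 3. Other pairs of ring bonds would give fragments that each need their own stereocentres. Here one catalytic step builds the ring, two skeletal bonds and both C2 and C4 from an achiral and a racemic partner. The forward reaction must deliver the branched five-membered adduct, the 2,4-trans relation and one absolute sense.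

**3 ⇒ 1 + 2 and 9 ⇒ 8.** The C2=C3 bond of 3 is a Knoevenagel bond between O-benzylvanillin 1 and dimethyl malonate 2. Bromide 9 is the benzyl ether of 4-bromo-2-methoxyphenol 8. All four starting materials (1, 2, 4, 8) are commercial.

## Roads not taken

**Alternative 1:** Carbon monoxide as C5.
- **Cut:** C4–C5 and C5–O1, with C5 supplied as carbon monoxide.
- **Key step:** palladium-catalysed cyclocarbonylation of the anti homopropargylic alcohol A2 to the (E)-α-benzylidene γ-butyrolactone A1.
- **Merits:** C5 comes from a one-carbon feedstock. Both aryl groups are in place before ring closure. The C2/C3 trans relation would come from an acyclic propargylation of 1 whose stereochemical course is well understood. Syn addition across the alkyne defines the alkene geometry.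
- **Weak points:** A1 has C5 at the carboxyl level and C4 as an sp2 carbon without oxygen on C7'. The benzylidene unit must be converted to C4–H/C7'–OH with two new stereocentres, and the 3,4-cis arrangement is then the less stable one α to a lactone carbonyl. The C5 carbonyl must also be taken down to a methylene, by Lewis-acid silane reduction beside two ionisable benzylic C–O bonds or by full reduction and re-closure. At least four further operations follow the key step.
- **Comparison:** the absolute and relative configuration at C2/C3 would rest on a reaction of known sense, which is better than relying on a ligand whose sense must be established. Against this the chosen plan has C5 at the correct oxidation level from the start, locks 3,4-cis by ring fusion, and needs eight steps in all.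

**Alternative 2:** Photocycloaddition, then cyclobutene cleavage.
- **Cut:** C3–C9 and C4–C7'.
- **Key step:** [2+2] photocycloaddition of butenolide A4 with arylalkyne A5 to the cis-fused cyclobutene A3, the alkyne adding anti to the aryl group.
- **Merits:** one step brings in all remaining carbons and fixes C2, C3 and C4 relative to each other exactly as required, with no chiral catalyst beyond what makes A4. It reaches the full skeleton in fewer steps than any other plan.
- **Weak points:** the orientation that puts the aryl-bearing alkyne carbon on C4 is one of two regiochemical outcomes and is not assured. A5 and the electron-rich arenes absorb competitively. A4 has a doubly activated γ-hydrogen and racemises easily. Cleaving the cyclobutene of A3 turns C9 into an aldehyde and C7' into an aryl ketone, so C4 lies between two carbonyl groups and epimerises readily. C3 then carries a formyl group β to the benzylic acyloxy bond at C2, which invites elimination. C5 (lactone carbonyl), C9 and C7' must afterwards be reduced to three different levels.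
- **Comparison:** in skeletal and stereochemical economy of the key step this road is better. The chosen plan offers configurationally stable intermediates throughout, no redox adjustment at C5, and catalyst control of absolute configuration.

**Alternative 3:** Ketene–alkene [2+2], then Baeyer–Villiger.
- **Cut:** C3–C4 and C9–C7'.
- **Key step:** the ketene generated from acid chloride A7 with Et3N adds across its tethered Z-styrenyl alkene to give cyclobutanone A6, closing the tetrahydrofuran at the same time. Baeyer–Villiger oxidation with migration of the benzylic carbon would give lactone 13 of the chosen route.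
- **Merits:** one stereocentre (C2 in A7, accessible by reliable asymmetric methods) would control all others in a stereospecific cycloaddition, and the endgame from 13 is shared. In independence from a chiral ligand of unproven sense this road is as good as or better than the chosen one.
- **Weak points:** the tether demands that the ketene carbonyl carbon bond to C7', but an electron-rich styrene prefers bonding at C4 with charge developing at the benzylic carbon, which leads to a bridged skeleton. The Z-alkene must be made and kept. A7 is a β-alkoxy acyl chloride that can lose its alkoxide under Et3N. A6 is an α-aryl cyclobutanone with the aryl group on the concave face and epimerises easily to the wrong C7' configuration. The peracid must spare two electron-rich rings.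
- **Comparison:** the chosen plan has a ring-forming step without a regiochemical conflict between tether and electronics, no base-labile α-aryl ketone, and a shorter path to 13 (six operations from commercial materials).

Key step: step 2

Assumption: the sense of induction of the phosphoramidite in step 2 cannot be assigned with certainty on paper; the ligand antipode that gives (2S,4S)-5 is to be fixed in a first run and the configuration of 5 secured before material is brought forward.

## Route

Step 1
Reactants: 1 4-(benzyloxy)-3-methoxybenzaldehyde; 2 dimethyl malonate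
Product: 3 dimethyl 2-[4-(benzyloxy)-3-methoxybenzylidene]malonate
Conditions: piperidine (0.1 equiv), AcOH (0.1 equiv), toluene, reflux, Dean–Stark trap
Reagents that add atoms: none
Why: Knoevenagel condensation under piperidinium acetate catalysis with azeotropic removal of water; the aldehyde cannot enolise and the two ester groups are identical, so no geometric isomers arise.

Step 2
Reactants: 3 dimethyl 2-[4-(benzyloxy)-3-methoxybenzylidene]malonate; 4 racemic 4-vinyl-1,3-dioxolan-2-one (vinylethylene carbonate)
Product: 5 dimethyl (2S,4S)-2-[4-(benzyloxy)-3-methoxyphenyl]-4-vinyltetrahydrofuran-3,3-dicarboxylate (aryl and vinyl trans)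
Conditions: Pd2(dba)3·CHCl3 (2.5 mol %), BINOL-derived N,N-bis(1-phenylethyl)phosphoramidite (10 mol %), THF, 25–40 °C
Reagents that add atoms: none
Why: Zerovalent palladium ionises 4 with loss of CO2 to a zwitterionic π-allylpalladium alkoxide, whose oxygen adds reversibly to C2 of 3 (oxa-Michael) and leaves a malonate anion next to the allyl unit. The carbanion attacks the substituted allyl terminus and forms C3–C4 in a 5-exo closure, the only ring closed here; attack at the CH2 terminus would need a seven-membered ring and should not compete. The closest known reaction type is the palladium-catalysed decarboxylative [3+2] cycloaddition of vinylethylene carbonates and vinyl epoxides with doubly activated alkenes under chiral phosphoramidite ligands. C4 is set by the ligand: the diastereomeric π-allyl complexes from racemic 4 interconvert by π–σ–π isomerisation through the unsubstituted terminus faster than they cyclise, so both enantiomers of 4 drain through one complex (dynamic kinetic asymmetric transformation). C2 is set in the same transition state, because the reversible oxygen addition lets the C2 epimers of the open adduct equilibrate (Curtin–Hammett) and the aryl group can settle on the ring face opposite the vinyl group, away from the ligand-bound allyl fragment. The step needs branched regioselectivity, the 2,4-trans relation and one absolute sense, (2S,4S); the soft doubly stabilised malonate nucleophile, the fast face exchange of a monosubstituted allyl unit and the chiral pocket of the ligand should secure them. C3 bears two identical esters and is not yet a stereocentre.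

Step 3
Reactants: 5 dimethyl (2S,4S)-2-[4-(benzyloxy)-3-methoxyphenyl]-4-vinyltetrahydrofuran-3,3-dicarboxylate
Product: 7 dimethyl (2S,4S)-2-[4-(benzyloxy)-3-methoxyphenyl]-4-formyltetrahydrofuran-3,3-dicarboxylate, via vicinal diol 6 (not isolated)
Conditions: K2OsO4·2H2O (2 mol %), NaIO4 (4 equiv), 2,6-lutidine (2 equiv), 1,4-dioxane/H2O 3:1, rt
Reagents that add atoms: osmium tetroxide formed in situ from K2OsO4·2H2O and NaIO4, O=[Os](=O)(=O)=O; sodium periodate as terminal oxidant that restores the osmium oxo groups, [Na+].[O-]I(=O)(=O)=O
Why: Lemieux–Johnson oxidative cleavage: dihydroxylation of the monosubstituted alkene to 6 and periodate cleavage in the same flask. The 2,6-lutidine buffer should prevent epimerisation at C4 and over-oxidation; the arenes, esters and cyclic benzylic ether are inert, and 7 is used at once.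

Step 4
Reactants: 8 4-bromo-2-methoxyphenol
Product: 9 1-(benzyloxy)-4-bromo-2-methoxybenzene
Conditions: BnBr, K2CO3, acetone, reflux
Reagents that add atoms: benzyl bromide, BrCc1ccccc1
Why: Williamson ether synthesis on the phenoxide; the aryl bromide is inert under these conditions.

Step 5
Reactants: 7 dimethyl (2S,4S)-2-[4-(benzyloxy)-3-methoxyphenyl]-4-formyltetrahydrofuran-3,3-dicarboxylate; 9 1-(benzyloxy)-4-bromo-2-methoxybenzene
Product: 12 methyl (3S,3aS,6S,6aR)-3,6-bis[4-(benzyloxy)-3-methoxyphenyl]-1-oxotetrahydro-1H,3H-furo[3,4-c]furan-6a(6H)-carboxylate, via arylmagnesium bromide 10 (not isolated), via hydroxy diester 11 (not isolated)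
Conditions: 9, Mg turnings, THF, 40 °C; then 7, THF, −78 °C; aq. NH4Cl at −78 °C; crude 11, DBU (0.2 equiv), CH2Cl2, rt
Reagents that add atoms: none
Why: Grignard formation by magnesium insertion, then 1,2-addition to the aldehyde, which at −78 °C outpaces attack on the two hindered esters; the cold quench removes excess reagent before the lactone exists. Felkin–Anh control by C4 sets C7': the quaternary C3 lies antiperiplanar to the incoming aryl group and the carbonyl oxygen sits on the C5 side (a magnesium chelate to O1 would point the same way), which gives the (S)-carbinol. DBU-catalysed transesterification then closes the γ-lactone (5-exo-trig) with the only ester that can reach, the one cis to C7', which makes C3 a stereocentre with C9 cis to C7'.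

Step 6
Reactants: 12 methyl (3S,3aS,6S,6aR)-3,6-bis[4-(benzyloxy)-3-methoxyphenyl]-1-oxotetrahydro-1H,3H-furo[3,4-c]furan-6a(6H)-carboxylate
Product: 13 (3S,3aS,6R,6aR)-3,6-bis[4-(benzyloxy)-3-methoxyphenyl]tetrahydro-1H,3H-furo[3,4-c]furan-1-one (cis-fused lactone)
Conditions: LiCl (3 equiv), H2O (2 equiv), DMSO, 140 °C
Reagents that add atoms: none
Why: Krapcho dealkoxycarbonylation: chloride removes the ester methyl group by SN2, the carboxylate loses CO2, and the lactone enolate is protonated to the cis-fused 2,7-dioxabicyclo[3.3.0]octane, the only strain-free fusion. C3–H therefore ends cis to C4–H and C9 trans to the C2 aryl group; that aryl group already sits on the convex face, so C2 has no drive to epimerise.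

Step 7
Reactants: 13 (3S,3aS,6R,6aR)-3,6-bis[4-(benzyloxy)-3-methoxyphenyl]tetrahydro-1H,3H-furo[3,4-c]furan-1-one
Product: 14 (S)-[4-(benzyloxy)-3-methoxyphenyl][(3S,4S,5R)-5-[4-(benzyloxy)-3-methoxyphenyl]-4-(hydroxymethyl)tetrahydrofuran-3-yl]methanol
Conditions: LiAlH4, THF, 0 °C → rt; H2O/aq. NaOH work-up
Reagents that add atoms: none
Why: LiAlH4 reduction of the γ-lactone to the 1,4-diol releases the primary alcohol at C9 and the secondary alcohol at C7' without touching a stereocentre; aryl benzyl ethers and the cyclic benzylic ether are stable to hydride.

Step 8
Reactants: 14 (S)-[4-(benzyloxy)-3-methoxyphenyl][(3S,4S,5R)-5-[4-(benzyloxy)-3-methoxyphenyl]-4-(hydroxymethyl)tetrahydrofuran-3-yl]methanol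
Product: 15 4-[(2R,3S,4S)-4-[(S)-hydroxy(4-hydroxy-3-methoxyphenyl)methyl]-3-(hydroxymethyl)tetrahydrofuran-2-yl]-2-methoxyphenol
Conditions: H2 (1 atm), 10% Pd/C, EtOAc/EtOH, rt
Reagents that add atoms: none
Why: Catalytic hydrogenolysis of the two aryl benzyl ethers under neutral conditions at atmospheric pressure; phenyl benzyl ethers are cleaved much faster than a secondary benzylic alcohol or a 2-aryltetrahydrofuran, and the reaction is stopped once 14 is consumed.

## Compound list

1 | 4-(benzyloxy)-3-methoxybenzaldehyde (O-benzylvanillin) | O=Cc1ccc(OCc2ccccc2)c(OC)c1 | starting material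
2 | dimethyl malonate | COC(=O)CC(=O)OC | starting material
3 | dimethyl 2-[4-(benzyloxy)-3-methoxybenzylidene]malonate | COC(=O)C(=Cc1ccc(OCc2ccccc2)c(OC)c1)C(=O)OC | intermediate
4 | racemic 4-vinyl-1,3-dioxolan-2-one (vinylethylene carbonate) | C=CC1COC(=O)O1 | starting material
5 | dimethyl (2S,4S)-2-[4-(benzyloxy)-3-methoxyphenyl]-4-vinyltetrahydrofuran-3,3-dicarboxylate (aryl and vinyl trans) | C=C[C@@H]1CO[C@@H](c2ccc(OCc3ccccc3)c(OC)c2)C1(C(=O)OC)C(=O)OC | intermediate
6 | dimethyl (2S,4S)-2-[4-(benzyloxy)-3-methoxyphenyl]-4-(1,2-dihydroxyethyl)tetrahydrofuran-3,3-dicarboxylate (both epimers at the carbinol carbon; not isolated) | OCC(O)[C@@H]1CO[C@@H](c2ccc(OCc3ccccc3)c(OC)c2)C1(C(=O)OC)C(=O)OC | intermediate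
7 | dimethyl (2S,4S)-2-[4-(benzyloxy)-3-methoxyphenyl]-4-formyltetrahydrofuran-3,3-dicarboxylate | O=C[C@@H]1CO[C@@H](c2ccc(OCc3ccccc3)c(OC)c2)C1(C(=O)OC)C(=O)OC | intermediate
8 | 4-bromo-2-methoxyphenol | COc1cc(Br)ccc1O | starting material
9 | 1-(benzyloxy)-4-bromo-2-methoxybenzene | COc1cc(Br)ccc1OCc1ccccc1 | intermediate
10 | [4-(benzyloxy)-3-methoxyphenyl]magnesium bromide (not isolated) | COc1cc([Mg]Br)ccc1OCc1ccccc1 | intermediate
11 | dimethyl (2S,4S)-2-[4-(benzyloxy)-3-methoxyphenyl]-4-[(S)-[4-(benzyloxy)-3-methoxyphenyl](hydroxy)methyl]tetrahydrofuran-3,3-dicarboxylate (not isolated) | COc1cc([C@@H](O)[C@@H]2CO[C@@H](c3ccc(OCc4ccccc4)c(OC)c3)C2(C(=O)OC)C(=O)OC)ccc1OCc1ccccc1 | intermediate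
12 | methyl (3S,3aS,6S,6aR)-3,6-bis[4-(benzyloxy)-3-methoxyphenyl]-1-oxotetrahydro-1H,3H-furo[3,4-c]furan-6a(6H)-carboxylate (cis-fused; 3-aryl on the concave face, 6-aryl on the convex face) | COc1cc([C@@H](O5)[C@@H]2CO[C@@H](c3ccc(OCc4ccccc4)c(OC)c3)[C@]2(C(=O)OC)C5=O)ccc1OCc1ccccc1 | intermediate
13 | (3S,3aS,6R,6aR)-3,6-bis[4-(benzyloxy)-3-methoxyphenyl]tetrahydro-1H,3H-furo[3,4-c]furan-1-one (cis-fused) | COc1cc([C@@H](O5)[C@@H]2CO[C@@H](c3ccc(OCc4ccccc4)c(OC)c3)[C@@H]2C5=O)ccc1OCc1ccccc1 | intermediate
14 | (S)-[4-(benzyloxy)-3-methoxyphenyl][(3S,4S,5R)-5-[4-(benzyloxy)-3-methoxyphenyl]-4-(hydroxymethyl)tetrahydrofuran-3-yl]methanol | COc1cc([C@@H](O)[C@@H]2CO[C@@H](c3ccc(OCc4ccccc4)c(OC)c3)[C@@H]2CO)ccc1OCc1ccccc1 | intermediate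
15 | 4-[(2R,3S,4S)-4-[(S)-hydroxy(4-hydroxy-3-methoxyphenyl)methyl]-3-(hydroxymethyl)tetrahydrofuran-2-yl]-2-methoxyphenol | COc1cc([C@@H](O)[C@@H]2CO[C@@H](c3ccc(O)c(OC)c3)[C@@H]2CO)ccc1O | target

## Step count and least certain steps

Total step count: 8. Longest linear sequence: 7 (steps 1, 2, 3, 5, 6, 7, 8); step 4 is a one-step side branch.

**Step 2 (key step).** The most likely failure is that the zwitterion is not intercepted. With its electron-donating aryl group, 3 is a weak acceptor, so the palladium alkoxide may lose a β-hydrogen (isomerisation to an enal) or oligomerise with further 4. The second concern is incomplete control of the 2,4-trans relation or of the absolute sense in the ring-closing allylation; a minor 2,4-cis isomer would have to be removed by chromatography. The fallback raises the electrophilicity of the acceptor. It sets out from 1 and 4. Compound 1 is condensed with 2,2-dimethyl-1,3-dioxane-4,6-dione to the arylidene Meldrum's acid F1. F1 undergoes the same palladium cycloaddition with 4 to give the spirocyclic adduct F2. The acylal is opened with NaOMe in MeOH, with loss of acetone, to the half ester F3 (as its sodium salt), which is methylated with MeI in DMF. The sequence comes back to the route at 5.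

**Step 5.** The most likely failure is erosion of facial selectivity at C7'. A magnesium chelate between the formyl oxygen and the cis ester would turn the opposite carbonyl face to the reagent and compete with the open Felkin–Anh arrangement. Enolisation of the aldehyde by the basic reagent, with epimerisation at C4, is a lesser concern. The fallback replaces substrate control by reagent control and sets out from 7. Pinnick oxidation (NaClO2, NaH2PO4, 2-methyl-2-butene, t-BuOH/H2O) gives the carboxylic acid F4. Oxalyl chloride with catalytic DMF converts it into the acid chloride F5. Acylation of Grignard reagent 10 with F5 under Fe(acac)3 catalysis at −78 °C gives the aryl ketone F6. Corey–Bakshi–Shibata reduction with the methyl oxazaborolidine and BH3·SMe2 should give 11; the catalyst antipode is chosen to give the (S)-carbinol, with the aryl group expected to act as the larger substituent. DBU then closes the lactone, and the sequence comes back to the route at 12.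

**Step 6.** The most likely failure is heterolysis or chloride opening of the benzylic lactone C7'–O bond at 140 °C. The para-oxygenated ring stabilises the cation, and re-closure would favour the convex, wrong configuration at C7'. A second possibility is E1cB opening of the tetrahydrofuran from the lactone enolate. The fallback avoids hot nucleophilic chloride and sets out from 12. The methyl ester is hydrolysed with Me3SnOH in 1,2-dichloroethane at 80 °C to the lactone acid F7. This malonic-type acid is decarboxylated by warming in toluene at about 100 °C, and the sequence comes back to the route at 13.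

**Step 8.** The most likely failure is over-reduction: hydrogenolysis of the C7'–OH bond, and less probably of the C2–O1 bond, both activated by para-oxygen, during or after debenzylation. The fallback shields the carbinol and sets out from 14. Both hydroxyl groups are silylated (TBSCl, imidazole, DMF) to the bis(silyl) ether F8. The benzyl groups are removed by hydrogenolysis (H2, Pd/C, EtOAc) to the bisphenol F9. The silyl groups are removed with Bu4NF buffered with AcOH in THF, and the sequence comes back to the route at 15.

## Further compounds

F1 | step 2 | 5-[4-(benzyloxy)-3-methoxybenzylidene]-2,2-dimethyl-1,3-dioxane-4,6-dione | CC1(C)OC(=O)C(=Cc2ccc(OCc3ccccc3)c(OC)c2)C(=O)O1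
F2 | step 2 | (1S,4S)-1-[4-(benzyloxy)-3-methoxyphenyl]-4-ethenyl-8,8-dimethyl-2,7,9-trioxaspiro[4.5]decane-6,10-dione | C=C[C@@H]1CO[C@@H](c2ccc(OCc3ccccc3)c(OC)c2)C13C(=O)OC(C)(C)OC3=O
F3 | step 2 | (2S,4S)-2-[4-(benzyloxy)-3-methoxyphenyl]-3-(methoxycarbonyl)-4-vinyltetrahydrofuran-3-carboxylic acid (either configuration at C3; handled as its sodium salt) | C=C[C@@H]1CO[C@@H](c2ccc(OCc3ccccc3)c(OC)c2)C1(C(=O)O)C(=O)OC
F4 | step 5 | (3S,5S)-5-[4-(benzyloxy)-3-methoxyphenyl]-4,4-bis(methoxycarbonyl)tetrahydrofuran-3-carboxylic acid | OC(=O)[C@@H]1CO[C@@H](c2ccc(OCc3ccccc3)c(OC)c2)C1(C(=O)OC)C(=O)OC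
F5 | step 5 | dimethyl (2S,4S)-2-[4-(benzyloxy)-3-methoxyphenyl]-4-(chlorocarbonyl)tetrahydrofuran-3,3-dicarboxylate | ClC(=O)[C@@H]1CO[C@@H](c2ccc(OCc3ccccc3)c(OC)c2)C1(C(=O)OC)C(=O)OC
F6 | step 5 | dimethyl (2S,4S)-4-[4-(benzyloxy)-3-methoxybenzoyl]-2-[4-(benzyloxy)-3-methoxyphenyl]tetrahydrofuran-3,3-dicarboxylate | COc1cc(C(=O)[C@@H]2CO[C@@H](c3ccc(OCc4ccccc4)c(OC)c3)C2(C(=O)OC)C(=O)OC)ccc1OCc1ccccc1
F7 | step 6 | (3S,3aS,6S,6aR)-3,6-bis[4-(benzyloxy)-3-methoxyphenyl]-1-oxotetrahydro-1H,3H-furo[3,4-c]furan-6a(6H)-carboxylic acid | COc1cc([C@@H](O5)[C@@H]2CO[C@@H](c3ccc(OCc4ccccc4)c(OC)c3)[C@]2(C(=O)O)C5=O)ccc1OCc1ccccc1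
F8 | step 8 | bis(tert-butyldimethylsilyl) ether of 14 at the C7' and C9 hydroxyl groups | COc1cc([C@@H](O[Si](C)(C)C(C)(C)C)[C@@H]2CO[C@@H](c3ccc(OCc4ccccc4)c(OC)c3)[C@@H]2CO[Si](C)(C)C(C)(C)C)ccc1OCc1ccccc1
F9 | step 8 | bis(tert-butyldimethylsilyl) ether of 15 at the C7' and C9 hydroxyl groups (free phenols) | COc1cc([C@@H](O[Si](C)(C)C(C)(C)C)[C@@H]2CO[C@@H](c3ccc(O)c(OC)c3)[C@@H]2CO[Si](C)(C)C(C)(C)C)ccc1O
A1 | alternative 1 | (E)-3-(4-benzyloxy-3-methoxybenzylidene)-5-(4-benzyloxy-3-methoxyphenyl)-4-(tert-butyldimethylsilyloxymethyl)dihydrofuran-2-one (4,5-trans) | COc1cc(/C=C2/C(=O)O[C@@H](c3ccc(OCc4ccccc4)c(OC)c3)[C@@H]2CO[Si](C)(C)C(C)(C)C)ccc1OCc1ccccc1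
A2 | alternative 1 | (1R,2S)-1,4-bis[4-(benzyloxy)-3-methoxyphenyl]-2-[(tert-butyldimethylsilyloxy)methyl]but-3-yn-1-ol (anti) | O[C@@H](c1ccc(OCc2ccccc2)c(OC)c1)[C@@H](C#Cc1ccc(OCc2ccccc2)c(OC)c1)CO[Si](C)(C)C(C)(C)C
A3 | alternative 2 | 4,7-bis(4-benzyloxy-3-methoxyphenyl)-3-oxabicyclo[3.2.0]hept-6-en-2-one (cyclobutene anti to the 4-aryl group) | O=C1O[C@@H](c2ccc(OCc3ccccc3)c(OC)c2)[C@@H]2C=C(c3ccc(OCc4ccccc4)c(OC)c3)[C@H]12
A4 | alternative 2 | (R)-5-[4-(benzyloxy)-3-methoxyphenyl]furan-2(5H)-one | O=C1O[C@@H](c2ccc(OCc3ccccc3)c(OC)c2)C=C1
A5 | alternative 2 | 1-(benzyloxy)-4-ethynyl-2-methoxybenzene | C#Cc1ccc(OCc2ccccc2)c(OC)c1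
A6 | alternative 3 | 2,6-bis(4-benzyloxy-3-methoxyphenyl)-3-oxabicyclo[3.2.0]heptan-7-one (2-aryl exo, 6-aryl endo) | COc1cc([C@@H]5[C@@H]2CO[C@@H](c3ccc(OCc4ccccc4)c(OC)c3)[C@@H]2C5=O)ccc1OCc1ccccc1
A7 | alternative 3 | (R)-3-[4-(benzyloxy)-3-methoxyphenyl]-3-[(Z)-3-[4-(benzyloxy)-3-methoxyphenyl]allyloxy]propanoyl chloride | O=C(Cl)C[C@@H](OC/C=C\c1ccc(OCc2ccccc2)c(OC)c1)c1ccc(OCc2ccccc2)c(OC)c1
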